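**Plan**
- Retrosynthesis: after removal of two silyl and two benzyl ethers, the central ring (ring B) is cut at C1–C2 and C5–C6. Its pattern (C1 ester carbonyl to the ring A oxygen, C2 hydroxyl, C4 oxygen acylated by ring C, C6 methyl) is that of a resorcylate formed from a 1,3-dioxygenated cyclohexa-1,3-diene and a but-2-ynoate.
- The diene is then cut at its enol-ester C–O bond (ring C acid chloride plus a 3-silyloxycyclohexenone), and the ynoate at its aryl-ester C–O bond (methyl orsellinate plus but-2-ynoic acid).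
- Forward: rings A and C both come from methyl orsellinate, and each is first joined by an ester to one half of the future ring B. Ring B, the only ring formed, arises last by [4+2] addition and loss of ethylene, followed by two deprotections.
- Stereochemistry: the target has no stereocentre; the bridgehead centres of the transient cycloadduct vanish on aromatisation.

Key step: step 8

Remark on the chemistry: the target SMILES has no stereogenic element, so "single enantiomer" is taken to mean the achiral compound as drawn and no asymmetric step is needed.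

**Route**

Step 1
Reactants: 1 methyl orsellinate (methyl 2,4-dihydroxy-6-methylbenzoate)
Product: 2 methyl 2,4-bis(benzyloxy)-6-methylbenzoate
Conditions: BnBr (2.5 equiv), K2CO3, DMF, 60 °C
Reagents that add atoms: benzyl bromide, BrCc1ccccc1
Why: Williamson etherification of both phenols; warm carbonate in DMF should also alkylate the hydrogen-bonded 2-OH, and the methyl ester is inert.

Step 2
Reactants: 2 methyl 2,4-bis(benzyloxy)-6-methylbenzoate
Product: 3 2,4-bis(benzyloxy)-6-methylbenzoic acid
Conditions: KOH, DMSO/H2O (4:1), 90 °C; then aq. HCl, 0 °C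
Reagents that add atoms: potassium hydroxide, [K+].[OH-]
Why: Saponification of a doubly ortho-substituted benzoate needs hot hydroxide in aqueous DMSO, conditions under which aryl benzyl ethers are stable.

Step 3
Reactants: 3 2,4-bis(benzyloxy)-6-methylbenzoic acid
Product: 4 2,4-bis(benzyloxy)-6-methylbenzoyl chloride
Conditions: (COCl)2, DMF (cat.), CH2Cl2, 0 °C → rt; evaporate, use crude
Reagents that add atoms: oxalyl chloride, O=C(Cl)C(=O)Cl
Why: Acid chloride formation through the Vilsmeier-type chloroiminium catalyst is mild enough to leave the benzyl ethers untouched.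

Step 4
Reactants: 5 cyclohexane-1,3-dione
Product: 6 3-[(tert-butyldimethylsilyl)oxy]cyclohex-2-en-1-one
Conditions: TBSCl, Et3N, CH2Cl2, 0 °C → rt
Reagents that add atoms: tert-butyldimethylsilyl chloride, CC(C)(C)[Si](C)(C)Cl
Why: O-silylation of the enol form of the 1,3-dione gives the vinylogous silyl ester; TBS is chosen because it should survive LDA and prolonged heating.

Step 5
Reactants: 6 3-[(tert-butyldimethylsilyl)oxy]cyclohex-2-en-1-one; 4 2,4-bis(benzyloxy)-6-methylbenzoyl chloride
Product: 8 5-[(tert-butyldimethylsilyl)oxy]cyclohexa-1,5-dien-1-yl 2,4-bis(benzyloxy)-6-methylbenzoate, via lithium dienolate 7 (not isolated)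
Conditions: LDA, THF, –78 °C; DMPU, then 4 in THF, –78 → –20 °C; pH 7 buffer; Et3N-deactivated silica
Reagents that add atoms: lithium diisopropylamide, CC(C)N([Li])C(C)C (its lithium appears only in 7; 8 takes no non-hydrogen atom from a reagent)
Why: Kinetic deprotonation at the α'-CH2 (C6) of the vinylogous ester gives the cross-conjugated dienolate, and the hard, hindered aroyl chloride in THF/DMPU should acylate it on oxygen (enol ester formation), which puts the aroyloxy group on the inner diene carbon and leaves the silyloxy group at the diene terminus.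

Step 6
Reactants: 1 methyl orsellinate; 9 but-2-ynoic acid
Product: 10 methyl 4-(but-2-ynoyloxy)-2-hydroxy-6-methylbenzoate
Conditions: DCC, DMAP (5 mol %), CH2Cl2, 0 °C → rt
Reagents that add atoms: none
Why: Steglich esterification; the 2-OH is tied up in a hydrogen bond to the ester carbonyl, so only the free 4-OH should be acylated.

Step 7
Reactants: 10 methyl 4-(but-2-ynoyloxy)-2-hydroxy-6-methylbenzoate
Product: 11 methyl 4-(but-2-ynoyloxy)-2-[(tert-butyldimethylsilyl)oxy]-6-methylbenzoate
Conditions: TBSOTf, 2,6-lutidine, CH2Cl2, 0 °C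
Reagents that add atoms: tert-butyldimethylsilyl triflate, CC(C)(C)[Si](C)(C)OS(=O)(=O)C(F)(F)F
Why: A silyl triflate with a non-nucleophilic base silylates even a chelated phenol without adding to the ynoate, and masks the acidic OH that could otherwise protodesilylate the diene during step 8.

Step 8
Reactants: 8 5-[(tert-butyldimethylsilyl)oxy]cyclohexa-1,5-dien-1-yl 2,4-bis(benzyloxy)-6-methylbenzoate; 11 methyl 4-(but-2-ynoyloxy)-2-[(tert-butyldimethylsilyl)oxy]-6-methylbenzoate
Product: 13 methyl 4-({4-[(2,4-bis(benzyloxy)-6-methylbenzoyl)oxy]-2-[(tert-butyldimethylsilyl)oxy]-6-methylbenzoyl}oxy)-2-[(tert-butyldimethylsilyl)oxy]-6-methylbenzoate, via bicyclo[2.2.2]octadiene cycloadduct 12 (not isolated)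
Conditions: 8 (1.5 equiv), BHT (cat.), mesitylene (2 M), Ar, 140 °C then reflux (165 °C)
Reagents that add atoms: none
Why: A thermal normal-demand [4+2] cycloaddition between the electron-rich diene of 8 and the aryl ynoate 11 gives bicyclo[2.2.2]octa-2,5-diene 12, whose ethano bridge then leaves as ethylene in a retro-[4+2] driven by aromatisation of ring B (Alder–Rickert reaction). The closest known case is the reaction of 1,3-bis(silyloxy)cyclohexa-1,3-dienes with alk-2-ynoates to give 2,4-dioxygenated 6-alkylbenzoates; here one silyloxy donor is replaced by a weaker aroyloxy donor, which is offset by the more electron-poor aryl ynoate. Ring B is closed by the concerted intermolecular cycloaddition itself, both new σ bonds (ring B C1–C2 and C5–C6) forming suprafacially across the s-cis diene held by the six-membered ring, and the cycloreversion only removes the two-carbon bridge. The two bridgehead centres of 12 form as a racemate and disappear with the ethylene, so 13 has no stereocentre and no stereocontrol is required. The selectivity needed is regiochemical: the terminal silyloxy group and the inner aroyloxy group both place the largest HOMO coefficient on the unsubstituted CH terminus, which bonds to the methyl-bearing β-carbon of the ynoate, so the silyloxy carbon joins the α-carbon and ends ortho to the new ester. Neutral heating without acid or base should leave the hindered aryl esters, the benzyl ethers and both silyl ethers intact.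

Step 9
Reactants: 13 bis-silyl dibenzyl tridepside
Product: 14 methyl 4-({4-[(2,4-bis(benzyloxy)-6-methylbenzoyl)oxy]-2-hydroxy-6-methylbenzoyl}oxy)-2-hydroxy-6-methylbenzoate
Conditions: TBAF/AcOH (1:1.2), THF, 0 °C
Reagents that add atoms: none
Why: Fluoride cleaves both aryl silyl ethers, and the acetic acid buffer protonates the phenoxides at once so that the three hindered aryl esters should not be transesterified.

Step 10
Reactants: 14 dibenzyl tridepside
Product: 15 methyl 4-({4-[(2,4-dihydroxy-6-methylbenzoyl)oxy]-2-hydroxy-6-methylbenzoyl}oxy)-2-hydroxy-6-methylbenzoate (target)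
Conditions: H2 (1 atm), 10% Pd/C, EtOAc, rt
Reagents that add atoms: none
Why: Hydrogenolysis of aryl benzyl ethers over palladium is neutral and should leave aryl esters and arene rings unreduced, the usual last step for a depside.

**Compound list**
1 | methyl orsellinate (methyl 2,4-dihydroxy-6-methylbenzoate) | COC(=O)c1c(C)cc(O)cc1O | starting material
2 | methyl 2,4-bis(benzyloxy)-6-methylbenzoate | COC(=O)c1c(C)cc(OCc2ccccc2)cc1OCc1ccccc1 | intermediate
3 | 2,4-bis(benzyloxy)-6-methylbenzoic acid | Cc1cc(OCc2ccccc2)cc(OCc2ccccc2)c1C(=O)O | intermediate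
4 | 2,4-bis(benzyloxy)-6-methylbenzoyl chloride | Cc1cc(OCc2ccccc2)cc(OCc2ccccc2)c1C(=O)Cl | intermediate
5 | cyclohexane-1,3-dione | O=C1CCCC(=O)C1 | starting material
6 | 3-[(tert-butyldimethylsilyl)oxy]cyclohex-2-en-1-one | CC(C)(C)[Si](C)(C)OC1=CC(=O)CCC1 | intermediate
7 | lithium 5-[(tert-butyldimethylsilyl)oxy]cyclohexa-1,5-dien-1-olate | [Li]OC1=CCCC(O[Si](C)(C)C(C)(C)C)=C1 | intermediate (not isolated)
8 | 5-[(tert-butyldimethylsilyl)oxy]cyclohexa-1,5-dien-1-yl 2,4-bis(benzyloxy)-6-methylbenzoate | CC(C)(C)[Si](C)(C)OC1=CC(OC(=O)c2c(C)cc(OCc3ccccc3)cc2OCc2ccccc2)=CCC1 | intermediate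
9 | but-2-ynoic acid | CC#CC(=O)O | starting material
10 | methyl 4-(but-2-ynoyloxy)-2-hydroxy-6-methylbenzoate | COC(=O)c1c(C)cc(OC(=O)C#CC)cc1O | intermediate
11 | methyl 4-(but-2-ynoyloxy)-2-[(tert-butyldimethylsilyl)oxy]-6-methylbenzoate | COC(=O)c1c(C)cc(OC(=O)C#CC)cc1O[Si](C)(C)C(C)(C)C | intermediate
12 | 3-[(tert-butyldimethylsilyl)oxy]-4-(methoxycarbonyl)-5-methylphenyl 5-{[2,4-bis(benzyloxy)-6-methylbenzoyl]oxy}-1-[(tert-butyldimethylsilyl)oxy]-3-methylbicyclo[2.2.2]octa-2,5-diene-2-carboxylate (racemic) | CC(C)(C)[Si](C)(C)OC12C=C(OC(=O)c3c(C)cc(OCc4ccccc4)cc3OCc3ccccc3)C(CC1)C(C)=C2C(=O)Oc1cc(C)c(C(=O)OC)c(O[Si](C)(C)C(C)(C)C)c1 | intermediate (not isolated)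
13 | methyl 4-({4-[(2,4-bis(benzyloxy)-6-methylbenzoyl)oxy]-2-[(tert-butyldimethylsilyl)oxy]-6-methylbenzoyl}oxy)-2-[(tert-butyldimethylsilyl)oxy]-6-methylbenzoate | COC(=O)c1c(C)cc(OC(=O)c2c(C)cc(OC(=O)c3c(C)cc(OCc4ccccc4)cc3OCc3ccccc3)cc2O[Si](C)(C)C(C)(C)C)cc1O[Si](C)(C)C(C)(C)C | intermediate
14 | methyl 4-({4-[(2,4-bis(benzyloxy)-6-methylbenzoyl)oxy]-2-hydroxy-6-methylbenzoyl}oxy)-2-hydroxy-6-methylbenzoate | COC(=O)c1c(C)cc(OC(=O)c2c(C)cc(OC(=O)c3c(C)cc(OCc4ccccc4)cc3OCc3ccccc3)cc2O)cc1O | intermediate
15 | methyl 4-({4-[(2,4-dihydroxy-6-methylbenzoyl)oxy]-2-hydroxy-6-methylbenzoyl}oxy)-2-hydroxy-6-methylbenzoate | COC(=O)c1c(C)cc(OC(=O)c2c(C)cc(OC(=O)c3c(C)cc(O)cc3O)cc2O)cc1O | target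

**Totals**
Total step count: 10. Longest linear sequence: 7 (steps 1, 2, 3, 5, 8, 9, 10).

**Steps most likely to fail**

Step 8. The mixed silyloxy/aroyloxy diene may add too slowly to the β-methyl ynoate and be lost by thermal desilylation or acyl migration before it reacts, or the ethylene extrusion may stall. The fallback is the classical depside esterification, with no cycloaddition, setting out from 4 and 1. Commercial 2,4-dihydroxy-6-methylbenzaldehyde F1 is acylated at its non-chelated 4-OH with 4 (pyridine, CH2Cl2) to give 4-formyl-3-hydroxy-5-methylphenyl 2,4-bis(benzyloxy)-6-methylbenzoate F2. Pinnick oxidation (NaClO2, NaH2PO4, 2-methylbut-2-ene, t-BuOH/H2O) gives 4-{[2,4-bis(benzyloxy)-6-methylbenzoyl]oxy}-2-hydroxy-6-methylbenzoic acid F3. This acid is condensed with the free 4-OH of 1 through its mixed trifluoroacetic anhydride (TFAA, toluene, rt) to give 14, where the route is rejoined before step 10.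

Step 5. Acylation of the kinetic dienolate by the doubly ortho-substituted acid chloride may be slow enough to allow C-acylation or proton exchange to the extended dienolate, and the enol ester may hydrolyse on isolation. The fallback puts the ring C acyl group on after the ring is built, setting out from 6. LDA then TMSCl gives tert-butyldimethyl({3-[(trimethylsilyl)oxy]cyclohexa-1,3-dien-1-yl}oxy)silane F4 by ordinary kinetic enolate silylation. Heating F4 with 11 as in step 8 gives, through the bicyclo[2.2.2]octadiene adduct F5, the arene methyl 2-[(tert-butyldimethylsilyl)oxy]-4-({2-[(tert-butyldimethylsilyl)oxy]-6-methyl-4-[(trimethylsilyl)oxy]benzoyl}oxy)-6-methylbenzoate F6. Mild methanolysis (citric acid, MeOH, 0 °C) should cleave only the aryl trimethylsilyl ether to give the phenol methyl 2-[(tert-butyldimethylsilyl)oxy]-4-({2-[(tert-butyldimethylsilyl)oxy]-4-hydroxy-6-methylbenzoyl}oxy)-6-methylbenzoate F7. Acylation of this free para-phenol with 4 (Et3N, DMAP cat., CH2Cl2) gives 13, where the route is rejoined before step 9.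

Step 2. Hydrolysis of the doubly ortho-substituted methyl ester may stall, and forcing it risks attack on the benzyl ethers. The fallback builds the acid from the aldehyde oxidation level. Orcinol (5-methylbenzene-1,3-diol) F8 is dibenzylated (BnBr, K2CO3, DMF) to 1,3-bis(benzyloxy)-5-methylbenzene F9. Vilsmeier–Haack formylation (POCl3, DMF), para to one benzyloxy group and ortho to the other, gives 2,4-bis(benzyloxy)-6-methylbenzaldehyde F10. Pinnick oxidation of F10 gives 3, where the route is rejoined before step 3.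

**Further compounds**
F1 | step 8 | 2,4-dihydroxy-6-methylbenzaldehyde | Cc1cc(O)cc(O)c1C=O
F2 | step 8 | 4-formyl-3-hydroxy-5-methylphenyl 2,4-bis(benzyloxy)-6-methylbenzoate | Cc1cc(OCc2ccccc2)cc(OCc2ccccc2)c1C(=O)Oc1cc(C)c(C=O)c(O)c1
F3 | step 8 | 4-{[2,4-bis(benzyloxy)-6-methylbenzoyl]oxy}-2-hydroxy-6-methylbenzoic acid | Cc1cc(OCc2ccccc2)cc(OCc2ccccc2)c1C(=O)Oc1cc(C)c(C(=O)O)c(O)c1
F4 | step 5 | tert-butyldimethyl({3-[(trimethylsilyl)oxy]cyclohexa-1,3-dien-1-yl}oxy)silane | CC(C)(C)[Si](C)(C)OC1=CC(O[Si](C)(C)C)=CCC1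
F5 | step 5 | 3-[(tert-butyldimethylsilyl)oxy]-4-(methoxycarbonyl)-5-methylphenyl 1-[(tert-butyldimethylsilyl)oxy]-3-methyl-5-[(trimethylsilyl)oxy]bicyclo[2.2.2]octa-2,5-diene-2-carboxylate (racemic) | CC(C)(C)[Si](C)(C)OC12C=C(O[Si](C)(C)C)C(CC1)C(C)=C2C(=O)Oc1cc(C)c(C(=O)OC)c(O[Si](C)(C)C(C)(C)C)c1
F6 | step 5 | methyl 2-[(tert-butyldimethylsilyl)oxy]-4-({2-[(tert-butyldimethylsilyl)oxy]-6-methyl-4-[(trimethylsilyl)oxy]benzoyl}oxy)-6-methylbenzoate | COC(=O)c1c(C)cc(OC(=O)c2c(C)cc(O[Si](C)(C)C)cc2O[Si](C)(C)C(C)(C)C)cc1O[Si](C)(C)C(C)(C)C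
F7 | step 5 | methyl 2-[(tert-butyldimethylsilyl)oxy]-4-({2-[(tert-butyldimethylsilyl)oxy]-4-hydroxy-6-methylbenzoyl}oxy)-6-methylbenzoate | COC(=O)c1c(C)cc(OC(=O)c2c(C)cc(O)cc2O[Si](C)(C)C(C)(C)C)cc1O[Si](C)(C)C(C)(C)C
F8 | step 2 | orcinol (5-methylbenzene-1,3-diol) | Cc1cc(O)cc(O)c1
F9 | step 2 | 1,3-bis(benzyloxy)-5-methylbenzene | Cc1cc(OCc2ccccc2)cc(OCc2ccccc2)c1
F10 | step 2 | 2,4-bis(benzyloxy)-6-methylbenzaldehyde | Cc1cc(OCc2ccccc2)cc(OCc2ccccc2)c1C=O
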